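**Retrosynthetic overview**
1. The C2-symmetric tetraene is cut at its central C(sp2)–C(sp2) bond. Both halves come from oxidative homocoupling of one (E)-dienylboronate.
2. The cyclohexene (ring A) of that half is opened at its C=C bond. It is made by ring-closing enyne metathesis of an acyclic epoxy-enynol, with boron delivered by a vinylboronate in the same operation.
3. Key step: the oxirane C–O bonds are formed by catalyst-controlled dioxirane epoxidation of the trisubstituted olefin. It is placed before metathesis because it sets the third stereocentre and removes the one olefin that would divert ruthenium into a cyclopentene-forming ring closure.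
4. The enynol (carbinol next to the quaternary carbon) comes from chiral-acid-catalysed geranylboration of pent-4-ynal. Building blocks are geraniol, B2pin2, pent-4-yn-1-ol and vinylBpin.
5. Ring order: oxirane first, cyclohexene second. The final dimerisation duplicates both.

Assumption: the SMILES is read as drawn. It is a C2-symmetric dimer, each half (1R,2S) in the ring (hydroxyl and epoxyethyl chain cis) with an (R)-oxirane, and both olefins of the link are E.

**Step 1**
Reactants: 1 geraniol, (2E)-3,7-dimethylocta-2,6-dien-1-ol; 2 bis(pinacolato)diboron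
Product: 3 (E)-geranylboronic acid pinacol ester
Conditions: [Pd(MeCN)4](BF4)2 (5 mol %), 2 (1.2 equiv), DMSO/MeOH 1:1, 40 °C
Reagents that add atoms: none
Why: Palladium-catalysed direct borylation of an allylic alcohol (Miyaura-type borylation via an η3-allylpalladium species whose C–OH bond is activated by the diboron reagent) puts boron on the unhindered primary terminus and keeps the E-trisubstituted olefin that later encodes the relative configuration, and no stereocentre is formed.

**Step 2**
Reactants: 4 pent-4-yn-1-ol
Product: 5 pent-4-ynal
Conditions: 2-iodoxybenzoic acid (IBX, 1.5 equiv), EtOAc, 75 °C; filter, concentrate cold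
Reagents that add atoms: none
Why: IBX oxidation of a primary alcohol stops at the aldehyde, does not touch the terminal alkyne and is worked up by filtration only, which suits the volatile product, and no stereocentre is formed.

**Step 3**
Reactants: 3 (E)-geranylboronic acid pinacol ester; 5 pent-4-ynal
Product: 7 (5R,6S)-6-ethenyl-6,10-dimethylundec-9-en-1-yn-5-ol, via pinacol borate ester 6 (not isolated)
Conditions: 3 (1.2 equiv), (S)-3,3'-bis(2,4,6-triisopropylphenyl)-1,1'-binaphthyl-2,2'-diyl hydrogen phosphate [(S)-TRIP, 5 mol %], 4 Å MS, toluene, −30 → 0 °C; then aq NaHCO3, 23 °C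
Reagents that add atoms: none
Why: Chiral-phosphoric-acid-catalysed allylboration runs through a closed chair (Zimmerman–Traxler) transition state in which the E-geranyl geometry places the homoprenyl chain pseudo-equatorial and the methyl pseudo-axial, fixing the anti hydroxyl/homoprenyl relationship (cis once ring A is closed), while the (S)-acid, the mirror image of the (R)-acid that directs allyl transfer to the Re face, opens the Si face of 5, so the carbinol carbon becomes R and the quaternary carbon S.

**Step 4 (key step)**
Reactants: 7 (5R,6S)-6-ethenyl-6,10-dimethylundec-9-en-1-yn-5-ol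
Product: 8 (3S,4R)-3-{2-[(2R)-3,3-dimethyloxiran-2-yl]ethyl}-3-methyloct-1-en-7-yn-4-ol
Conditions: 1,2:4,5-di-O-isopropylidene-β-D-erythro-2,3-hexodiulo-2,6-pyranose (Shi ketone, 30 mol %), KHSO5 as 2KHSO5·KHSO4·K2SO4 (1.4 equiv), K2CO3 (5.8 equiv), Bu4NHSO4 (4 mol %), MeCN/(MeO)2CH2 1:2, aq Na2B4O7/Na2(EDTA) buffer pH 10.5, 0 °C
Reagents that add atoms: potassium peroxymonosulfate, KHSO5, [K+].[O-]S(=O)(=O)OO
Why: Shi asymmetric epoxidation, in which the dioxirane generated from the D-fructose-derived ketone transfers oxygen through a spiro transition state to the only electron-rich trisubstituted olefin and gives the (R)-oxirane while the neopentyl vinyl group, the alkyne and the hindered alcohol are inert at pH 10.5 and 0 °C; this C–O bond formation is the pivot of the route because it sets the last stereocentre of the half, builds the first ring and removes the 1,6-diene motif that would otherwise ring-close to a cyclopentene in step 5.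

**Step 5**
Reactants: 8 (3S,4R)-3-{2-[(2R)-3,3-dimethyloxiran-2-yl]ethyl}-3-methyloct-1-en-7-yn-4-ol; 9 vinylboronic acid pinacol ester
Product: 11 (1R,2S)-2-{2-[(2R)-3,3-dimethyloxiran-2-yl]ethyl}-2-methyl-4-[(E)-2-(4,4,5,5-tetramethyl-1,3,2-dioxaborolan-2-yl)ethenyl]cyclohex-3-en-1-ol, via vinylcyclohexenol 10 (not isolated)
Conditions: 9 (3 equiv), second-generation Hoveyda–Grubbs catalyst (H2IMes)Cl2Ru=CH(2-iPrOC6H4) (2 × 4 mol %), toluene (0.02 M), 60 °C, slow Ar sparge
Reagents that add atoms: none
Why: Proposed new method: ring-closing enyne metathesis in which a vinylboronate takes over the role that ethene normally plays as alkylidene shuttle, so that ring A and the boron handle are made in one operation; Ru=CH(Bpin), formed from the catalyst and 9, adds to the terminal alkyne with the usual cross-enyne regiochemistry (carbene carbon to the CH terminus), the resulting vinylcarbene Ru=C(R)–CH=CH(Bpin) sits six atoms from the neopentyl vinyl group and closes the cyclohexene, the released Ru=CH2 is turned back into Ru=CH(Bpin) by 9 with loss of ethene, and the competing methylidene cycle only gives diene 10, which ordinary cross-metathesis with 9 funnels into the same product, so every productive cycle converges on 11; the bulky Bpin group makes the new disubstituted olefin E under thermodynamic control, the trisubstituted ring olefin next to the quaternary carbon is too hindered for secondary metathesis, and epoxide, alcohol and all three stereocentres are spectators; the closest known reaction types are ring-closing enyne metathesis under ethene, tandem ring-closing enyne metathesis/cross-metathesis with acrylates or styrenes, and cross-metathesis of vinylboronates with terminal olefins.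

**Step 6**
Reactants: 11 (E)-dienylboronate (two molecules)
Product: 12 target, (1R,1'R,2S,2'S)-4,4'-[(1E,3E)-buta-1,3-diene-1,4-diyl]bis(2-{2-[(2R)-3,3-dimethyloxiran-2-yl]ethyl}-2-methylcyclohex-3-en-1-ol)
Conditions: Pd(OAc)2 (5 mol %), K2CO3 (2 equiv), O2 (1 atm), THF/H2O 4:1, 23 °C, dark
Reagents that add atoms: none
Why: Palladium-catalysed aerobic oxidative homocoupling of an alkenylboronate, in which two stereoretentive transmetalations onto divalent palladium and reductive elimination forge the central C(sp2)–C(sp2) bond with both link olefins E, O2 returns zerovalent palladium to the divalent state, the mild base at room temperature spares the non-allylic epoxides and free alcohols, no stereocentre is touched, and pairing of two enantioenriched halves removes the minor enantiomer as a separable hetero-dimer (Horeau-type amplification).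

**Compound list**
1 | geraniol, (2E)-3,7-dimethylocta-2,6-dien-1-ol | CC(C)=CCC/C(C)=C/CO | starting material
2 | bis(pinacolato)diboron | CC1(C)OB(OC1(C)C)B1OC(C)(C)C(C)(C)O1 | starting material
3 | 2-[(2E)-3,7-dimethylocta-2,6-dien-1-yl]-4,4,5,5-tetramethyl-1,3,2-dioxaborolane | CC(C)=CCC/C(C)=C/CB1OC(C)(C)C(C)(C)O1 | intermediate
4 | pent-4-yn-1-ol | C#CCCCO | starting material
5 | pent-4-ynal | C#CCCC=O | intermediate
6 | 2-{[(5R,6S)-6-ethenyl-6,10-dimethylundec-9-en-1-yn-5-yl]oxy}-4,4,5,5-tetramethyl-1,3,2-dioxaborolane | CC(C)=CCC[C@@](C)(C=C)[C@H](OB1OC(C)(C)C(C)(C)O1)CCC#C | intermediate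
7 | (5R,6S)-6-ethenyl-6,10-dimethylundec-9-en-1-yn-5-ol | CC(C)=CCC[C@@](C)(C=C)[C@H](O)CCC#C | intermediate
8 | (3S,4R)-3-{2-[(2R)-3,3-dimethyloxiran-2-yl]ethyl}-3-methyloct-1-en-7-yn-4-ol | CC1(C)O[C@@H]1CC[C@@](C)(C=C)[C@H](O)CCC#C | intermediate
9 | 2-ethenyl-4,4,5,5-tetramethyl-1,3,2-dioxaborolane | C=CB1OC(C)(C)C(C)(C)O1 | starting material
10 | (1R,2S)-2-{2-[(2R)-3,3-dimethyloxiran-2-yl]ethyl}-4-ethenyl-2-methylcyclohex-3-en-1-ol | CC1(C)O[C@@H]1CC[C@@]1(C)C=C(C=C)CC[C@H]1O | intermediate
11 | (1R,2S)-2-{2-[(2R)-3,3-dimethyloxiran-2-yl]ethyl}-2-methyl-4-[(E)-2-(4,4,5,5-tetramethyl-1,3,2-dioxaborolan-2-yl)ethenyl]cyclohex-3-en-1-ol | CC1(C)O[C@@H]1CC[C@@]1(C)C=C(/C=C/B2OC(C)(C)C(C)(C)O2)CC[C@H]1O | intermediate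
12 | (1R,1'R,2S,2'S)-4,4'-[(1E,3E)-buta-1,3-diene-1,4-diyl]bis(2-{2-[(2R)-3,3-dimethyloxiran-2-yl]ethyl}-2-methylcyclohex-3-en-1-ol) | CC1(C)O[C@@H]1CC[C@@]1(C)C=C(/C=C/C=C/C2=C[C@](C)(CC[C@H]3OC3(C)C)[C@H](O)CC2)CC[C@H]1O | target

**Step count**
Total: 6 steps. Longest linear sequence: 5 steps (1 → 3 → 7 → 8 → 11 → 12; the branch from 4 has the same length).

**Three steps most likely to fail**

Risk 1, step 5 (the new method). Compound 9 may intercept the alkyne and give acyclic boryl-dienes that close only slowly onto the hindered vinyl group. The catalyst may also die before convergence. The fallback sets out from 8 and comes back at 11, and it separates ring closure from boron transfer so that only established reactions are used. The ring is closed alone by ring-closing enyne metathesis with ethene as the shuttle: second-generation Grubbs catalyst (H2IMes)(PCy3)Cl2Ru=CHPh (5 mol %), ethene 1 atm, CH2Cl2, 40 °C. Diene 10 is isolated and purified. Boron is then attached to the finished ring in a separate cross-metathesis with 9, using second-generation Hoveyda–Grubbs catalyst (H2IMes)Cl2Ru=CH(2-iPrOC6H4) (5 mol %) in CH2Cl2 at 40 °C. This detour makes nothing that is not already in the compound list (F0).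

Risk 2, step 6. Protodeboronation, over-oxidation or E/Z erosion of the tetraene can occur under palladium and O2. The fallback sets out from 11 and comes back at 12, and it replaces the oxidative homocoupling by a non-oxidative Suzuki–Miyaura cross-coupling of two differentiated halves. Half of 11 is converted with iodine and NaOH (THF, 0 °C, retention of geometry) into the (E)-dienyl iodide F1. This is coupled with the other half of 11 under Pd(PPh3)4 (5 mol %) and aq K3PO4 in degassed THF at 23 °C in the dark.

Risk 3, step 3. The hindered γ,γ-disubstituted boronate may react slowly under acid catalysis, and a linear aliphatic aldehyde may give lower enantioselectivity. The fallback sets out from 1 (with 5) and comes back at 7, and it moves from catalyst control to reagent control.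
- Geraniol is borylated with B2(OH)4 (H2PdCl4 cat., DMSO/H2O, 23 °C) to (E)-geranylboronic acid F2.
- F2 is esterified with diisopropyl L-tartrate (MgSO4, Et2O) to the tartrate geranylboronate F3.
- F3 adds to the Si face of 5 in toluene at −78 °C (4 Å MS) through the same chair transition state, giving the tartrate borate F4.
- F4 is hydrolysed with water to 7.
- The expected 75–85 % ee is upgraded in the dimerisation.

**Further compounds**
F0 | step 5 | none | none
F1 | step 6 | (1R,2S)-2-{2-[(2R)-3,3-dimethyloxiran-2-yl]ethyl}-4-[(E)-2-iodoethenyl]-2-methylcyclohex-3-en-1-ol | CC1(C)O[C@@H]1CC[C@@]1(C)C=C(/C=C/I)CC[C@H]1O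
F2 | step 3 | [(2E)-3,7-dimethylocta-2,6-dien-1-yl]boronic acid | CC(C)=CCC/C(C)=C/CB(O)O
F3 | step 3 | diisopropyl (4R,5R)-2-[(2E)-3,7-dimethylocta-2,6-dien-1-yl]-1,3,2-dioxaborolane-4,5-dicarboxylate | CC(C)=CCC/C(C)=C/CB1O[C@@H](C(=O)OC(C)C)[C@H](C(=O)OC(C)C)O1
F4 | step 3 | diisopropyl (4R,5R)-2-{[(5R,6S)-6-ethenyl-6,10-dimethylundec-9-en-1-yn-5-yl]oxy}-1,3,2-dioxaborolane-4,5-dicarboxylate | CC(C)=CCC[C@@](C)(C=C)[C@H](OB1O[C@@H](C(=O)OC(C)C)[C@H](C(=O)OC(C)C)O1)CCC#C
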